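**Retrosynthetic overview**
- Target 16 comes from its octa-O-benzyl ether 15 by one hydrogenolysis; the C4–H bond of 15 comes from ionic hydride reduction of carbinol 13, with hydride entering anti to the 2-aryl group, which fixes the 2,4-cis (2S,4S) upper unit.
- The interflavan C4–C8 bond comes from 1,2-addition of 8-lithio-penta-O-benzylcatechin 12 to (2S)-flavanone 7; (+)-catechin supplies the lower C2 and C3 centres.
- Flavanone 7 comes from chalcone 5, whose Cα–Cβ bond (flavan C3–C2) is the key C–C bond: an intermolecular Claisen–Schmidt aldol condensation joins the ring A acetophenone 2 and the ring B aldehyde 3.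
- Upper C2 is set by kinetic resolution of racemic flavanone 6 (asymmetric transfer hydrogenation) and then relays its configuration to C4.
- Ring order: the upper ring C is the only ring built (oxa-Michael closure after the aldol); all aromatic rings and the lower ring C are bought in.

Assumption: the target is taken exactly as drawn, (2S,4S) in the upper flavan unit and (2R,3S), that is (+)-catechin, in the lower unit; racemates and epimer mixtures are written without stereodescriptors at the centres concerned.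

**Route**

Step 1
Reactants: 1 2',4'-dihydroxyacetophenone
Product: 2 4'-benzyloxy-2'-hydroxyacetophenone
Conditions: BnBr (1.05 equiv), K2CO3 (1.1 equiv), acetone, reflux, 6 h
Reagents that add atoms: benzyl bromide, BrCc1ccccc1
Why: Williamson ether synthesis that is selective for the 4'-OH because the 2'-OH is locked in a hydrogen bond to the ketone and is far less acidic and nucleophilic; no stereocentre is involved.

Step 2
Reactants: 2 4'-benzyloxy-2'-hydroxyacetophenone; 3 3,4-bis(benzyloxy)benzaldehyde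
Product: 5 (E)-1-(4-benzyloxy-2-hydroxyphenyl)-3-[3,4-bis(benzyloxy)phenyl]prop-2-en-1-one, via aldol adduct 4 (not isolated)
Conditions: KOH (50% aq, 5 equiv), EtOH/THF, rt, 48 h; then 1 M HCl to pH 3
Reagents that add atoms: none
Why: Intermolecular Claisen–Schmidt aldol condensation in which the potassium enolate of methyl ketone 2 adds to the non-enolisable aldehyde 3 and the β-hydroxy ketone 4 dehydrates by E1cB to the conjugated (E)-enone, so the racemic carbinol centre of 4 disappears and the ring A and ring B fragments are joined through the future C3–C2 bond.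

Step 3
Reactants: 5 (E)-1-(4-benzyloxy-2-hydroxyphenyl)-3-[3,4-bis(benzyloxy)phenyl]prop-2-en-1-one
Product: 6 racemic 7-benzyloxy-2-[3,4-bis(benzyloxy)phenyl]chroman-4-one
Conditions: NaOAc (5 equiv), EtOH, reflux, 24 h; recovered 5 recycled
Reagents that add atoms: none
Why: Intramolecular oxa-Michael addition (chalcone–flavanone isomerisation, 6-endo-trig) of the 2'-phenol onto the enone closes ring C under mild base, forming C2 as a racemate that is resolved in the next step.

Step 4
Reactants: 6 racemic 7-benzyloxy-2-[3,4-bis(benzyloxy)phenyl]chroman-4-one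
Product: 7 (2S)-7-benzyloxy-2-[3,4-bis(benzyloxy)phenyl]chroman-4-one
Conditions: RuCl(p-cymene)[(R,R)-TsDPEN] (1 mol %), HCO2H/Et3N (5:2), EtOAc, 25 °C, stopped at about 55% conversion; chromatography
Reagents that add atoms: none
Why: Kinetic resolution by Noyori-type asymmetric transfer hydrogenation, in which the (R,R)-catalyst delivers hydride to the carbonyl face that gives a (4R)-carbinol and this face is the favoured axial one anti to the 2-aryl group only in (2R)-6, so (2R)-6 is reduced quickly to the cis-flavan-4-ol while unreacted (2S)-7 is recovered in high ee.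

Step 5
Reactants: 8 (+)-catechin
Product: 9 5,7,3',4'-tetra-O-benzyl-(+)-catechin
Conditions: BnBr (4.3 equiv), K2CO3 (5 equiv), DMF, −10 °C to rt, N2, 16 h; recrystallisation
Reagents that add atoms: benzyl bromide, BrCc1ccccc1
Why: Williamson ether synthesis under weak-base conditions alkylates only the four phenolic hydroxyls and leaves the much less acidic secondary 3-OH free, while the C2 and C3 stereocentres from the chiral pool are not touched.

Step 6
Reactants: 9 5,7,3',4'-tetra-O-benzyl-(+)-catechin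
Product: 10 8-bromo-5,7,3',4'-tetra-O-benzyl-(+)-catechin
Conditions: NBS (1.0 equiv), CH2Cl2, −78 °C to rt
Reagents that add atoms: N-bromosuccinimide, O=C1CCC(=O)N1Br
Why: Electrophilic aromatic bromination of the phloroglucinol-type ring A takes place once and regioselectively at C8, the position flanked by the ring oxygen and the 7-benzyloxy group, as is established for tetra-O-benzyl flavan-3-ols; no stereocentre is touched.

Step 7
Reactants: 10 8-bromo-5,7,3',4'-tetra-O-benzyl-(+)-catechin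
Product: 11 8-bromo-3,5,7,3',4'-penta-O-benzyl-(+)-catechin
Conditions: NaH (1.5 equiv), BnBr (1.3 equiv), DMF, 0 °C to rt, 3 h
Reagents that add atoms: benzyl bromide, BrCc1ccccc1
Why: Williamson ether synthesis on the sodium alkoxide removes the only acidic proton before the organolithium step, with retention at C3 because the C3–O bond is not broken.

Step 8
Reactants: 11 8-bromo-3,5,7,3',4'-penta-O-benzyl-(+)-catechin; 7 (2S)-7-benzyloxy-2-[3,4-bis(benzyloxy)phenyl]chroman-4-one
Product: 13 (2S)-7-benzyloxy-2-[3,4-bis(benzyloxy)phenyl]-4-[(2R,3S)-3,5,7-tris(benzyloxy)-2-[3,4-bis(benzyloxy)phenyl]chroman-8-yl]chroman-4-ol (both C4 epimers), via 8-lithio penta-O-benzylcatechin 12 (not isolated)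
Conditions: 11 (1.5 equiv), t-BuLi (3.0 equiv), THF, −78 °C, 30 min; then 7 (1.0 equiv) in THF, −78 to −20 °C; H2O
Reagents that add atoms: none
Why: Bromine–lithium exchange gives aryllithium 12, which is stabilised by two ortho oxygens and undergoes 1,2-addition to the flavanone carbonyl at low temperature faster than it enolises it, creating the C4–C8 interflavan bond without touching C2, while the configuration of the new carbinol carbon is irrelevant because it is planarised in the next step.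

Step 9
Reactants: 13 (2S)-7-benzyloxy-2-[3,4-bis(benzyloxy)phenyl]-4-[(2R,3S)-3,5,7-tris(benzyloxy)-2-[3,4-bis(benzyloxy)phenyl]chroman-8-yl]chroman-4-ol
Product: 15 (2R,3S)-3,5,7-tris(benzyloxy)-2-[3,4-bis(benzyloxy)phenyl]-8-[(2S,4S)-7-benzyloxy-2-[3,4-bis(benzyloxy)phenyl]chroman-4-yl]chromane, via chroman-4-ylium trifluoroacetate 14 (not isolated)
Conditions: n-Bu3SnH (5 equiv), CF3CO2H (10 equiv), CH2Cl2, 0 °C, 1 h
Reagents that add atoms: none
Why: Ionic hydrogenation in which acid ionises the doubly benzylic tertiary alcohol to the planar C4 cation 14 and tributyltin hydride attacks along the axial trajectory on the face anti to the equatorial 2-aryl group (chair-like transition state), so the C4 aryl group ends up equatorial and cis to the 2-aryl group, which is the (4S) configuration.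

Step 10
Reactants: 15 (2R,3S)-3,5,7-tris(benzyloxy)-2-[3,4-bis(benzyloxy)phenyl]-8-[(2S,4S)-7-benzyloxy-2-[3,4-bis(benzyloxy)phenyl]chroman-4-yl]chromane
Product: 16 (2R,3S)-2-(3,4-dihydroxyphenyl)-8-[(2S,4S)-2-(3,4-dihydroxyphenyl)-7-hydroxychroman-4-yl]chromane-3,5,7-triol (target)
Conditions: H2 (1 atm), Pd(OH)2/C (20 wt %), THF/MeOH/H2O (20:1:1), rt, 6 h; filtration through Celite under N2, lyophilisation
Reagents that add atoms: none
Why: Catalytic hydrogenolysis cleaves the seven aryl benzyl ethers and the 3-O-benzyl ether as toluene much faster than the cyclic benzylic C2–O bonds or the C4–C8 bond, so all four stereocentres are carried unchanged into the target.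

**Compound list**

1 | 2',4'-dihydroxyacetophenone | CC(=O)c1ccc(O)cc1O | starting material
2 | 4'-benzyloxy-2'-hydroxyacetophenone | CC(=O)c1ccc(OCc2ccccc2)cc1O | intermediate
3 | 3,4-bis(benzyloxy)benzaldehyde | O=Cc1ccc(OCc2ccccc2)c(OCc2ccccc2)c1 | starting material
4 | aldol adduct, racemic 1-(4-benzyloxy-2-hydroxyphenyl)-3-[3,4-bis(benzyloxy)phenyl]-3-hydroxypropan-1-one (not isolated) | O=C(CC(O)c1ccc(OCc2ccccc2)c(OCc2ccccc2)c1)c1ccc(OCc2ccccc2)cc1O | intermediate
5 | (E)-1-(4-benzyloxy-2-hydroxyphenyl)-3-[3,4-bis(benzyloxy)phenyl]prop-2-en-1-one (chalcone) | O=C(/C=C/c1ccc(OCc2ccccc2)c(OCc2ccccc2)c1)c1ccc(OCc2ccccc2)cc1O | intermediate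
6 | racemic 7-benzyloxy-2-[3,4-bis(benzyloxy)phenyl]chroman-4-one | O=C1CC(c2ccc(OCc3ccccc3)c(OCc3ccccc3)c2)Oc2cc(OCc3ccccc3)ccc12 | intermediate
7 | (2S)-7-benzyloxy-2-[3,4-bis(benzyloxy)phenyl]chroman-4-one | O=C1C[C@@H](c2ccc(OCc3ccccc3)c(OCc3ccccc3)c2)Oc2cc(OCc3ccccc3)ccc12 | intermediate
8 | (+)-catechin, (2R,3S)-2-(3,4-dihydroxyphenyl)chromane-3,5,7-triol | Oc1cc(O)c2c(c1)O[C@H](c1ccc(O)c(O)c1)[C@@H](O)C2 | starting material
9 | 5,7,3',4'-tetra-O-benzyl-(+)-catechin, (2R,3S)-5,7-bis(benzyloxy)-2-[3,4-bis(benzyloxy)phenyl]chroman-3-ol | c1ccccc1COc1cc(OCc3ccccc3)c2c(c1)O[C@H](c1ccc(OCc3ccccc3)c(OCc3ccccc3)c1)[C@@H](O)C2 | intermediate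
10 | 8-bromo-5,7,3',4'-tetra-O-benzyl-(+)-catechin, (2R,3S)-5,7-bis(benzyloxy)-2-[3,4-bis(benzyloxy)phenyl]-8-bromochroman-3-ol | c1ccccc1COc1cc(OCc3ccccc3)c2c(c1Br)O[C@H](c1ccc(OCc3ccccc3)c(OCc3ccccc3)c1)[C@@H](O)C2 | intermediate
11 | 8-bromo-3,5,7,3',4'-penta-O-benzyl-(+)-catechin, (2R,3S)-3,5,7-tris(benzyloxy)-2-[3,4-bis(benzyloxy)phenyl]-8-bromochromane | c1ccccc1COc1cc(OCc3ccccc3)c2c(c1Br)O[C@H](c1ccc(OCc3ccccc3)c(OCc3ccccc3)c1)[C@@H](OCc1ccccc1)C2 | intermediate
12 | 8-lithio-3,5,7,3',4'-penta-O-benzyl-(+)-catechin (not isolated) | c1ccccc1COc1cc(OCc3ccccc3)c2c(c1[Li])O[C@H](c1ccc(OCc3ccccc3)c(OCc3ccccc3)c1)[C@@H](OCc1ccccc1)C2 | intermediate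
13 | (2S)-7-benzyloxy-2-[3,4-bis(benzyloxy)phenyl]-4-[(2R,3S)-3,5,7-tris(benzyloxy)-2-[3,4-bis(benzyloxy)phenyl]chroman-8-yl]chroman-4-ol, both C4 epimers | c1ccccc1COc1ccc2c(c1)O[C@H](c1ccc(OCc3ccccc3)c(OCc3ccccc3)c1)CC2(O)c1c(OCc3ccccc3)cc(OCc3ccccc3)c2c1O[C@H](c1ccc(OCc3ccccc3)c(OCc3ccccc3)c1)[C@@H](OCc1ccccc1)C2 | intermediate
14 | (2S)-7-benzyloxy-2-[3,4-bis(benzyloxy)phenyl]-4-[(2R,3S)-3,5,7-tris(benzyloxy)-2-[3,4-bis(benzyloxy)phenyl]chroman-8-yl]chroman-4-ylium trifluoroacetate (not isolated) | c1ccccc1COc1ccc2c(c1)O[C@H](c1ccc(OCc3ccccc3)c(OCc3ccccc3)c1)C[C+]2c1c(OCc3ccccc3)cc(OCc3ccccc3)c2c1O[C@H](c1ccc(OCc3ccccc3)c(OCc3ccccc3)c1)[C@@H](OCc1ccccc1)C2.[O-]C(=O)C(F)(F)F | intermediate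
15 | (2R,3S)-3,5,7-tris(benzyloxy)-2-[3,4-bis(benzyloxy)phenyl]-8-[(2S,4S)-7-benzyloxy-2-[3,4-bis(benzyloxy)phenyl]chroman-4-yl]chromane (octa-O-benzyl ether of the target, 2,4-cis) | c1ccccc1COc1ccc2c(c1)O[C@H](c1ccc(OCc3ccccc3)c(OCc3ccccc3)c1)C[C@@H]2c1c(OCc3ccccc3)cc(OCc3ccccc3)c2c1O[C@H](c1ccc(OCc3ccccc3)c(OCc3ccccc3)c1)[C@@H](OCc1ccccc1)C2 | intermediate
16 | (2R,3S)-2-(3,4-dihydroxyphenyl)-8-[(2S,4S)-2-(3,4-dihydroxyphenyl)-7-hydroxychroman-4-yl]chromane-3,5,7-triol | Oc1ccc2c(c1)O[C@H](c1ccc(O)c(O)c1)C[C@@H]2c1c(O)cc(O)c2c1O[C@H](c1ccc(O)c(O)c1)[C@@H](O)C2 | target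

**Totals**

Total step count: 10. Longest linear sequence: 7 steps (steps 1, 2, 3, 4, 8, 9, 10); the catechin branch (steps 5, 6, 7) joins at step 8.

**Three steps most likely to fail**

Step 4 (kinetic resolution). The selectivity factor may be too low with three bulky benzyloxy groups, or the reduction may stall before the (2R)-enantiomer is consumed. The fallback gives up the resolution and lets the enantiopure catechin part act as the resolving handle. It sets out from racemic 6, which is added to 12 (made from 11) exactly as in step 8. This gives the carbinol mixture 7-benzyloxy-2-[3,4-bis(benzyloxy)phenyl]-4-[(2R,3S)-3,5,7-tris(benzyloxy)-2-[3,4-bis(benzyloxy)phenyl]chroman-8-yl]chroman-4-ol with both configurations at the upper C2 and C4 F1. CF3CO2H ionises it to the corresponding chroman-4-ylium trifluoroacetate with both configurations at the upper C2 F2, and n-Bu3SnH reduces this as in step 9 to a roughly 1:1 mixture of 15 and (2R,3S)-3,5,7-tris(benzyloxy)-2-[3,4-bis(benzyloxy)phenyl]-8-[(2R,4R)-7-benzyloxy-2-[3,4-bis(benzyloxy)phenyl]chroman-4-yl]chromane F3. Both are 2,4-cis and they are diastereomers, so they are separated on silica or by preparative HPLC, and the route is rejoined at 15.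

Step 8 (aryllithium addition). The aryllithium 12 may act as a base, enolising 7, which can then open by retro-oxa-Michael reaction to chalcone 5. The fallback makes the enolate on purpose and forms the bond by cross-coupling. It sets out from 7 and 11. Compound 7 is deprotonated with KN(SiMe3)2 (THF, −78 °C) and trapped at once with PhNTf2 as the enol triflate (2S)-7-benzyloxy-2-[3,4-bis(benzyloxy)phenyl]-2H-chromen-4-yl trifluoromethanesulfonate F4. Compound 11 is converted through 12 and i-PrOBpin into the boronic ester (2R,3S)-3,5,7-tris(benzyloxy)-2-[3,4-bis(benzyloxy)phenyl]-8-(4,4,5,5-tetramethyl-1,3,2-dioxaborolan-2-yl)chromane F5. Suzuki–Miyaura coupling of the two (Pd(OAc)2, SPhos, K3PO4, toluene/H2O, 60 °C) gives the flav-3-ene (2R,3S)-3,5,7-tris(benzyloxy)-2-[3,4-bis(benzyloxy)phenyl]-8-[(2S)-7-benzyloxy-2-[3,4-bis(benzyloxy)phenyl]-2H-chromen-4-yl]chromane F6. Under the conditions of step 9, CF3CO2H protonates F6 at C3 to the same cation 14, which n-Bu3SnH reduces with the same facial preference, so the route is rejoined at 15.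

Step 10 (global hydrogenolysis). Eight benzyl ethers, one of them on a secondary aliphatic oxygen, must be removed without hydrogenolysing the benzylic C2–O ring bonds, and the free polyphenol is air-sensitive. The fallback is a non-reductive debenzylation. It sets out from 15, which is treated with BCl3 (about 3 equiv per benzyl group) and pentamethylbenzene as benzyl cation scavenger in CH2Cl2 at −78 °C, then quenched with MeOH, and it comes back to the route at 16. This way makes no further compound (none F0).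

**Further compounds**

F1 | step 4 | 7-benzyloxy-2-[3,4-bis(benzyloxy)phenyl]-4-[(2R,3S)-3,5,7-tris(benzyloxy)-2-[3,4-bis(benzyloxy)phenyl]chroman-8-yl]chroman-4-ol, both configurations at the upper C2 and C4 | c1ccccc1COc1ccc2c(c1)OC(c1ccc(OCc3ccccc3)c(OCc3ccccc3)c1)CC2(O)c1c(OCc3ccccc3)cc(OCc3ccccc3)c2c1O[C@H](c1ccc(OCc3ccccc3)c(OCc3ccccc3)c1)[C@@H](OCc1ccccc1)C2
F2 | step 4 | 7-benzyloxy-2-[3,4-bis(benzyloxy)phenyl]-4-[(2R,3S)-3,5,7-tris(benzyloxy)-2-[3,4-bis(benzyloxy)phenyl]chroman-8-yl]chroman-4-ylium trifluoroacetate, both configurations at the upper C2 | c1ccccc1COc1ccc2c(c1)OC(c1ccc(OCc3ccccc3)c(OCc3ccccc3)c1)C[C+]2c1c(OCc3ccccc3)cc(OCc3ccccc3)c2c1O[C@H](c1ccc(OCc3ccccc3)c(OCc3ccccc3)c1)[C@@H](OCc1ccccc1)C2.[O-]C(=O)C(F)(F)F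
F3 | step 4 | (2R,3S)-3,5,7-tris(benzyloxy)-2-[3,4-bis(benzyloxy)phenyl]-8-[(2R,4R)-7-benzyloxy-2-[3,4-bis(benzyloxy)phenyl]chroman-4-yl]chromane | c1ccccc1COc1ccc2c(c1)O[C@@H](c1ccc(OCc3ccccc3)c(OCc3ccccc3)c1)C[C@H]2c1c(OCc3ccccc3)cc(OCc3ccccc3)c2c1O[C@H](c1ccc(OCc3ccccc3)c(OCc3ccccc3)c1)[C@@H](OCc1ccccc1)C2
F4 | step 8 | (2S)-7-benzyloxy-2-[3,4-bis(benzyloxy)phenyl]-2H-chromen-4-yl trifluoromethanesulfonate | O=S(=O)(OC1=C[C@@H](c2ccc(OCc3ccccc3)c(OCc3ccccc3)c2)Oc2cc(OCc3ccccc3)ccc12)C(F)(F)F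
F5 | step 8 | (2R,3S)-3,5,7-tris(benzyloxy)-2-[3,4-bis(benzyloxy)phenyl]-8-(4,4,5,5-tetramethyl-1,3,2-dioxaborolan-2-yl)chromane | c1ccccc1COc1cc(OCc3ccccc3)c2c(c1B4OC(C)(C)C(C)(C)O4)O[C@H](c1ccc(OCc3ccccc3)c(OCc3ccccc3)c1)[C@@H](OCc1ccccc1)C2
F6 | step 8 | (2R,3S)-3,5,7-tris(benzyloxy)-2-[3,4-bis(benzyloxy)phenyl]-8-[(2S)-7-benzyloxy-2-[3,4-bis(benzyloxy)phenyl]-2H-chromen-4-yl]chromane | c1ccccc1COc1ccc2c(c1)O[C@H](c1ccc(OCc3ccccc3)c(OCc3ccccc3)c1)C=C2c1c(OCc3ccccc3)cc(OCc3ccccc3)c2c1O[C@H](c1ccc(OCc3ccccc3)c(OCc3ccccc3)c1)[C@@H](OCc1ccccc1)C2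
F0 | step 10 | none | none
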